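**Retrosynthetic overview**

1. Feature: in the ring C1–C6, the quaternary carbinol C1 carries the exocyclic carbon C7 and sits next to oxygenated C6. These are the ipso (C1), ortho (C6) and carboxyl (C7) carbons of benzoic acid, so the carbocycle is the benzene ring itself and is never constructed.
2. Target ⇐ C5 silyl ether enone ⇐ enetriol: the C2 ketone comes from the C2 carbinol once the less hindered C5 hydroxyl is silylated. A base-induced Kornblum–DeLaMare opening of the endoperoxide is avoided because the more exposed H5 would probably place the ketone at C5.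
3. Enetriol ⇐ endoperoxide ⇐ trans-dibenzoate diene: the C2 and C5 oxygens come from singlet oxygen added across C2=C3–C4=C5 on the face of the C1 hydroxyl. The peroxide bridge is the only ring formed and is opened again.
4. Diene ⇐ cis-diol monobenzoate ⇐ triol ⇐ methyl ester ⇐ dienediol acid: the C6 benzoate by Mitsunobu inversion, the C7 benzoate after reduction of the carboxyl carbon.
5. Dienediol acid ⇐ benzoic acid: whole-cell ipso,ortho-cis-dihydroxylation forms the C1–O and C6–O bonds and sets the absolute configuration.

Key step: step 1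

Assumption: the dehydrogenase-deficient strain Ralstonia eutropha B9 is obtainable from a culture collection, and its NADH is regenerated by the growing cells and treated as a catalytic cofactor. C1 keeps the spatial arrangement set in step 1 throughout; its descriptor changes (S in 2 and 3, R in 4, 6, 7 and 8, S in 9 and 10, R in 11 and 12) only because the CIP ranks of its neighbours change.

**Route**

Step 1
Reactants: 1 benzoic acid (fed as its sodium salt)
Product: 2 (1S,2R)-1,2-dihydroxycyclohexa-3,5-diene-1-carboxylic acid
Conditions: Ralstonia eutropha B9 whole cells, fructose, mineral salts medium, fed-batch benzoate, air, 30 °C, pH 7; cells removed, pH 3 (HCl, 0 °C), EtOAc extraction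
Reagents that add atoms: dioxygen, O=O
Why: Benzoate 1,2-dioxygenase, a non-haem iron oxygenase with an iron–sulfur electron-relay cluster, binds benzoate through its carboxylate, activates O2 at the mononuclear iron centre with two electrons from NADH, and delivers both oxygen atoms suprafacially to the ipso carbon and one ortho carbon, so the two C–O bonds form on one face and the other four ring carbons remain as a conjugated diene. The closest known reaction type is the dioxygenase-mediated cis-dihydroxylation of arenes, here in its ipso,ortho mode, which is established for benzoic acid with this strain. No ring is closed; the benzene ring is only dearomatised. Both stereocentres (tertiary carbinol 1S, secondary carbinol 2R, cis) are fixed by the chiral active site, the only source of asymmetry in the route. The step needs ipso,ortho rather than ortho,meta regioselectivity and must stop at the diol: the first is secured by the enzyme's recognition of the carboxylate, the second by the mutant's lack of the cis-diol dehydrogenase that would otherwise convert 2 into catechol.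

Step 2
Reactants: 2 (1S,2R)-1,2-dihydroxycyclohexa-3,5-diene-1-carboxylic acid
Product: 3 methyl (1S,2R)-1,2-dihydroxycyclohexa-3,5-diene-1-carboxylate
Conditions: Me3SiCHN2 (hexanes solution), MeOH–toluene, 0 °C
Reagents that add atoms: (trimethylsilyl)diazomethane, C[Si](C)(C)C=[N+]=[N-]
Why: Diazoalkane esterification methylates the carboxylic acid under neutral conditions at 0 °C, avoiding the acid that would dehydrate the dienediol to an arene, and touches no stereocentre.

Step 3
Reactants: 3 methyl (1S,2R)-1,2-dihydroxycyclohexa-3,5-diene-1-carboxylate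
Product: 4 (1R,2R)-1-(hydroxymethyl)cyclohexa-3,5-diene-1,2-diol
Conditions: LiAlH4, THF, 0 °C; Na2SO4·10H2O quench, filtration
Reagents that add atoms: none
Why: LiAlH4 reduction of the ester gives the primary alcohol at C7; the diene is not conjugated with the ester and is inert to hydride, the two hydroxyls are only converted into alkoxides, and the salt-hydrate quench keeps the acid-labile triol at neutral to basic pH.

Step 4
Reactants: 4 (1R,2R)-1-(hydroxymethyl)cyclohexa-3,5-diene-1,2-diol; 5 benzoyl chloride
Product: 6 [(1R,6R)-1,6-dihydroxycyclohexa-2,4-dien-1-yl]methyl benzoate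
Conditions: BzCl (1.05 equiv), pyridine, CH2Cl2, −40 → −20 °C
Reagents that add atoms: benzoyl chloride (5), O=C(Cl)c1ccccc1
Why: Kinetically controlled acylation with an acid chloride and pyridine should take the primary C7 hydroxyl in preference to the secondary C6 hydroxyl beside the quaternary carbon and to the tertiary C1 hydroxyl, with no change at any stereocentre.

Step 5
Reactants: 6 [(1R,6R)-1,6-dihydroxycyclohexa-2,4-dien-1-yl]methyl benzoate; 1 benzoic acid
Product: 7 [(1R,6S)-6-(benzoyloxy)-1-hydroxycyclohexa-2,4-dien-1-yl]methyl benzoate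
Conditions: PPh3, DIAD, THF, 0 °C (betaine pre-formed); then PhCO2H and 6, −20 → 0 °C
Reagents that add atoms: benzoic acid (1), OC(=O)c1ccccc1
Why: In this Mitsunobu reaction the secondary C6 hydroxyl is activated on phosphorus and displaced by benzoate in an SN2 step with inversion, which turns the enzymatic cis-diol into the trans C1–OH/C6–OBz arrangement (C6 becomes S); the tertiary C1 hydroxyl cannot be displaced, quaternary C1 offers no β-hydrogen for elimination, and pre-forming the betaine keeps free azo compound away from the diene.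

Step 6
Reactants: 7 [(1R,6S)-6-(benzoyloxy)-1-hydroxycyclohexa-2,4-dien-1-yl]methyl benzoate
Product: 8 [(1S,4R,7R,8S)-8-(benzoyloxy)-7-hydroxy-2,3-dioxabicyclo[2.2.2]oct-5-en-7-yl]methyl benzoate (peroxide bridge from C2 to C5 of the former diene, syn to the tertiary hydroxyl, anti to the secondary benzoate)
Conditions: O2, visible light, tetraphenylporphyrin (cat.), CH2Cl2, −20 °C
Reagents that add atoms: dioxygen, O=O
Why: Photosensitised [4+2] cycloaddition of singlet oxygen to the cyclohexa-1,3-diene C2=C3–C4=C5 forms the C2–O and C5–O bonds suprafacially; the lower face carries both the C6 benzoate and the CH2OBz group on C1, so oxygen should add to the upper face, which holds only the C1 hydroxyl and H6, setting C5 (and C2) syn to the C1 hydroxyl and anti to the C6 benzoate.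

Step 7
Reactants: 8 [(1S,4R,7R,8S)-8-(benzoyloxy)-7-hydroxy-2,3-dioxabicyclo[2.2.2]oct-5-en-7-yl]methyl benzoate
Product: 9 [(1S,2S,5R,6S)-6-(benzoyloxy)-1,2,5-trihydroxycyclohex-3-en-1-yl]methyl benzoate
Conditions: Zn dust, AcOH, CH2Cl2, 0 °C → rt
Reagents that add atoms: none
Why: Dissolving-metal reduction cleaves only the O–O bond, so the cis-2-ene-1,4-diol keeps the C2 and C5 configurations set in the cycloaddition, and the benzoates and the alkene are untouched.

Step 8
Reactants: 9 [(1S,2S,5R,6S)-6-(benzoyloxy)-1,2,5-trihydroxycyclohex-3-en-1-yl]methyl benzoate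
Product: 10 [(1S,2S,5R,6S)-6-(benzoyloxy)-5-[(tert-butyldimethylsilyl)oxy]-1,2-dihydroxycyclohex-3-en-1-yl]methyl benzoate
Conditions: TBSCl (1.1 equiv), imidazole, DMF, 0 °C
Reagents that add atoms: tert-butyldimethylsilyl chloride, CC(C)(C)[Si](C)(C)Cl
Why: Regioselective silyl ether formation should occur at the C5 hydroxyl, whose neighbour C6 is a CH carbon, in preference to the C2 hydroxyl next to fully substituted C1 and to the tertiary C1 hydroxyl; no stereocentre is changed.

Step 9
Reactants: 10 [(1S,2S,5R,6S)-6-(benzoyloxy)-5-[(tert-butyldimethylsilyl)oxy]-1,2-dihydroxycyclohex-3-en-1-yl]methyl benzoate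
Product: 11 [(1R,5R,6S)-6-(benzoyloxy)-5-[(tert-butyldimethylsilyl)oxy]-1-hydroxy-2-oxocyclohex-3-en-1-yl]methyl benzoate
Conditions: IBX, DMSO, rt
Reagents that add atoms: none
Why: IBX oxidation converts the remaining secondary allylic C2 carbinol into the enone carbonyl without cleaving the C1–C2 glycol bond (IBX takes 1,2-diols to α-ketols), the tertiary C1 hydroxyl cannot be oxidised, and the neutral medium avoids vinylogous elimination of the C6 benzoate.

Step 10
Reactants: 11 [(1R,5R,6S)-6-(benzoyloxy)-5-[(tert-butyldimethylsilyl)oxy]-1-hydroxy-2-oxocyclohex-3-en-1-yl]methyl benzoate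
Product: 12 [(1R,5R,6S)-6-(benzoyloxy)-1,5-dihydroxy-2-oxocyclohex-3-en-1-yl]methyl benzoate (target)
Conditions: HF·pyridine, THF–pyridine, 0 °C → rt
Reagents that add atoms: none
Why: Fluoride-mediated desilylation with buffered HF·pyridine cleaves the Si–O bond of the secondary silyl ether with retention at C5 and without the basic conditions that would promote benzoyl migration or elimination in the γ-hydroxy enone.

**Compound list**

1 | benzoic acid | OC(=O)c1ccccc1 | starting material
2 | (1S,2R)-1,2-dihydroxycyclohexa-3,5-diene-1-carboxylic acid | OC(=O)[C@]1(O)C=CC=C[C@H]1O | intermediate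
3 | methyl (1S,2R)-1,2-dihydroxycyclohexa-3,5-diene-1-carboxylate | COC(=O)[C@]1(O)C=CC=C[C@H]1O | intermediate
4 | (1R,2R)-1-(hydroxymethyl)cyclohexa-3,5-diene-1,2-diol | OC[C@]1(O)C=CC=C[C@H]1O | intermediate
5 | benzoyl chloride | O=C(Cl)c1ccccc1 | starting material
6 | [(1R,6R)-1,6-dihydroxycyclohexa-2,4-dien-1-yl]methyl benzoate | O=C(OC[C@]1(O)C=CC=C[C@H]1O)c1ccccc1 | intermediate
7 | [(1R,6S)-6-(benzoyloxy)-1-hydroxycyclohexa-2,4-dien-1-yl]methyl benzoate | O=C(OC[C@]1(O)C=CC=C[C@@H]1OC(=O)c1ccccc1)c1ccccc1 | intermediate
8 | [(1S,4R,7R,8S)-8-(benzoyloxy)-7-hydroxy-2,3-dioxabicyclo[2.2.2]oct-5-en-7-yl]methyl benzoate | O=C(OC[C@]1(O)[C@@H]2C=C[C@@H](OO2)[C@@H]1OC(=O)c1ccccc1)c1ccccc1 | intermediate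
9 | [(1S,2S,5R,6S)-6-(benzoyloxy)-1,2,5-trihydroxycyclohex-3-en-1-yl]methyl benzoate | O=C(OC[C@]1(O)[C@@H](O)C=C[C@@H](O)[C@@H]1OC(=O)c1ccccc1)c1ccccc1 | intermediate
10 | [(1S,2S,5R,6S)-6-(benzoyloxy)-5-[(tert-butyldimethylsilyl)oxy]-1,2-dihydroxycyclohex-3-en-1-yl]methyl benzoate | O=C(OC[C@]1(O)[C@@H](O)C=C[C@@H](O[Si](C)(C)C(C)(C)C)[C@@H]1OC(=O)c1ccccc1)c1ccccc1 | intermediate
11 | [(1R,5R,6S)-6-(benzoyloxy)-5-[(tert-butyldimethylsilyl)oxy]-1-hydroxy-2-oxocyclohex-3-en-1-yl]methyl benzoate | O=C(OC[C@]1(O)C(=O)C=C[C@@H](O[Si](C)(C)C(C)(C)C)[C@@H]1OC(=O)c1ccccc1)c1ccccc1 | intermediate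
12 | [(1R,5R,6S)-6-(benzoyloxy)-1,5-dihydroxy-2-oxocyclohex-3-en-1-yl]methyl benzoate | O=C(OC[C@]1(O)C(=O)C=C[C@@H](O)[C@@H]1OC(=O)c1ccccc1)c1ccccc1 | target

**Totals and risks**

Total step count: 10. Longest linear sequence: 10 steps (1 → 12).

Steps most likely to fail:

Step 5 (Mitsunobu inversion at C6). The process at risk is the substitution itself. Benzoate may attack the activated dienyl system in SN2′ fashion at C4 or C2 instead of at the neopentyl-type C6. The dienyl C6–O bond may ionise to an arenium-type cation that rearomatises. The azo reagent may also consume the diene by cycloaddition or ene reaction. The fallback sets out from 6 and returns at 7. The cis-diol of 6 is closed with SOCl2 and Et3N in CH2Cl2 at 0 °C to the cyclic sulfite of 6, [2-oxido-3a,7a-dihydro-1,3,2-benzodioxathiol-3a-yl]methyl benzoate F1 (sulfur epimers). This is opened with caesium benzoate (PhCO2Cs) in DMF at 40–50 °C; only the secondary carbon C6 can be attacked, from the face opposite its oxygen, giving the caesium salt of the C1 sulfite half-ester of 7 F2. Brief treatment with dilute aqueous H2SO4 in THF should release SO2 and give 7.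

Step 8 (selective silylation of the C5 hydroxyl). Site selectivity between the two secondary allylic hydroxyls may be poor, and the base may promote benzoyl migration from O6 to O5. The fallback sets out from 9 and arrives directly at 12, removing steps 8–10. Triol 9 is heated with Bu2SnO in toluene at 80 °C over 4 Å sieves to give the O1,O2-dibutylstannylene acetal of 9 F3, formed only across the cis-vicinal C1/C2 diol. Brominolysis with Br2 (1 equiv) in CH2Cl2 at 0 °C should oxidise only the tin-bound secondary carbinol C2 to the ketone, leaving the isolated C5 hydroxyl alone.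

Step 4 (selective benzoylation of the primary hydroxyl). Over-acylation at the C6 hydroxyl, which would fix the wrong (retained) configuration, and losses of the water-soluble, acid-labile triol 4 are the likely failures. The fallback sets out from 3 and returns at 6, replacing kinetic selectivity by protecting-group control and avoiding 4 altogether. The only secondary hydroxyl of 3 is silylated with Et3SiCl and imidazole in DMF at 0 °C to methyl (1S,2R)-1-hydroxy-2-[(triethylsilyl)oxy]cyclohexa-3,5-diene-1-carboxylate F4. The ester is reduced with iBu2AlH in CH2Cl2 at −78 → 0 °C to (1R,6R)-1-(hydroxymethyl)-6-[(triethylsilyl)oxy]cyclohexa-2,4-dien-1-ol F5. Its only primary hydroxyl is benzoylated with BzCl and pyridine to [(1R,6R)-1-hydroxy-6-[(triethylsilyl)oxy]cyclohexa-2,4-dien-1-yl]methyl benzoate F6. The silyl ether is then removed with HF·pyridine in THF at 0 °C to give 6.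

**Further compounds**

F1 | step 5 | cyclic sulfite of 6: [2-oxido-3a,7a-dihydro-1,3,2-benzodioxathiol-3a-yl]methyl benzoate, cis ring fusion, sulfur epimers | O=C(OC[C@]12C=CC=C[C@H]1OS(=O)O2)c1ccccc1
F2 | step 5 | caesium salt of the C1 sulfite half-ester of 7 | O=C(OC[C@]1(OS(=O)[O-])C=CC=C[C@@H]1OC(=O)c1ccccc1)c1ccccc1.[Cs+]
F3 | step 8 | O1,O2-dibutylstannylene acetal of 9 | O=C(OC[C@@]12O[Sn](CCCC)(CCCC)O[C@H]2C=C[C@@H](O)[C@@H]1OC(=O)c1ccccc1)c1ccccc1
F4 | step 4 | methyl (1S,2R)-1-hydroxy-2-[(triethylsilyl)oxy]cyclohexa-3,5-diene-1-carboxylate | COC(=O)[C@]1(O)C=CC=C[C@H]1O[Si](CC)(CC)CC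
F5 | step 4 | (1R,6R)-1-(hydroxymethyl)-6-[(triethylsilyl)oxy]cyclohexa-2,4-dien-1-ol | OC[C@]1(O)C=CC=C[C@H]1O[Si](CC)(CC)CC
F6 | step 4 | [(1R,6R)-1-hydroxy-6-[(triethylsilyl)oxy]cyclohexa-2,4-dien-1-yl]methyl benzoate | O=C(OC[C@]1(O)C=CC=C[C@H]1O[Si](CC)(CC)CC)c1ccccc1
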